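## Retrosynthetic overview

1. The C3 ketone comes from oxidation of a secondary alcohol, and the C7 carbinol from equatorial MeCeCl2 addition to a C7 ketone (28).
2. The oxepane and cyclohexanone rings form together, last, by a Me3SiOTf-triggered epoxide-opening cascade of a bis-epoxy (Z)-silyl enol ether (26).
3. The two-carbon linker comes from cross-metathesis of an allyl-substituted hydroazulene (18) with a bis-epoxy vinyl ketone (24, from geranylacetone by Shi epoxidation).
4. The five- and seven-membered carbocycles form first, in one step, by an enantioselective intramolecular Buchner ring expansion of an anisole-derived diazoketone (6, from 3-methylanisole). The anisole oxygen becomes the C6 ketone that directs gem-dimethylation and allylation, and is finally exchanged for the C6 methyl.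
5. Stereochemical relay in the hydroazulene: C8a (Buchner) → C1 (MeCeCl2) → C3a/C8a (OH-directed hydrogenation) → C5 (equilibration).

Assumption: the sense of induction of Rh2(S-NTTL)4 in step 3 is taken to give the (8aR) product; if experiment shows the opposite, Rh2(R-NTTL)4 is used and nothing else changes.

Locants: azulene numbering (C1–C8a) for the left half, 1-benzoxepine numbering (O1–C9a) for the right half.

## Route

Step 1
Reactants: 1 3-methylanisole; 2 methyl vinyl ketone
Product: 3 4-(4-methoxy-2-methylphenyl)butan-2-one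
Conditions: TfOH (5 mol %), 1 (3 equiv), MeNO2, 0 °C → rt
Reagents that add atoms: none
Why: Friedel–Crafts conjugate (Michael-type) hydroarylation, in which the protonated enone attacks the most nucleophilic ring position, para to OMe and ortho to Me (the minor ortho-to-OMe isomer is removed by distillation); no stereocentre.

Step 2
Reactants: 3 4-(4-methoxy-2-methylphenyl)butan-2-one
Product: 6 1-diazo-4-(4-methoxy-2-methylphenyl)butan-2-one, via lithium enolate 4 (not isolated), via trifluoroacetyl diketone 5 (not isolated)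
Conditions: LiN(SiMe3)2, THF, −78 °C; CF3CO2CH2CF3; then MsN3, Et3N, H2O, MeCN, rt
Reagents that add atoms: methanesulfonyl azide, CS(=O)(=O)N=[N+]=[N-]
Why: Danheiser detrifluoroacetylative diazo transfer, in which kinetic deprotonation occurs at the methyl group, Claisen trifluoroacetylation activates only that carbon, and azide transfer with loss of the trifluoroacetyl group gives the terminal diazoketone.

Step 3
Reactants: 6 1-diazo-4-(4-methoxy-2-methylphenyl)butan-2-one
Product: 8 (8aR)-6-methoxy-4-methyl-3,8a-dihydroazulen-1(2H)-one, via norcaradiene 7 (not isolated)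
Conditions: Rh2(S-NTTL)4 (dirhodium tetrakis[N-(1,8-naphthaloyl)-(S)-tert-leucinate], 1 mol %), CH2Cl2, −20 °C → rt, slow addition; used at once
Reagents that add atoms: none
Why: Enantioselective intramolecular Buchner reaction, in which the rhodium carbene cyclopropanates the arene bond between the ipso carbon and the unsubstituted ortho carbon (the other ortho position is blocked by methyl, and the ring is activated by the para-methoxy group), norcaradiene 7 opens by 6π electrocyclisation to the cycloheptatriene, and the chiral carboxylate ligands choose the arene face and so set C8a.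

Step 4
Reactants: 8 (8aR)-6-methoxy-4-methyl-3,8a-dihydroazulen-1(2H)-one
Product: 11 (1S)-1-hydroxy-1,4-dimethyl-2,3,7,8-tetrahydroazulen-6(1H)-one, via tertiary alcohol 9 (not isolated), via cross-conjugated dienone 10 (not isolated)
Conditions: MeLi, CeCl3, THF, −78 °C; then 1 M HCl, THF, 0 °C; organic phase, DBU (0.2 equiv), CH2Cl2, rt
Reagents that add atoms: methyllithium, [Li]C; water, O
Why: Organocerium 1,2-addition (non-basic, so C8a–H is not enolised) occurs on the carbonyl face bearing C8a–H, anti to C8 of the seven-membered ring, which transfers the C8a chirality to C1 (1S); acid hydrolysis of the dienol ether and base-mediated proton shifts then give the most substituted, linearly conjugated dienone, in which only the robust C1 centre remains.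

Step 5
Reactants: 11 (1S)-1-hydroxy-1,4-dimethyl-2,3,7,8-tetrahydroazulen-6(1H)-one
Product: 12 (1S,3aS,8aS)-1-hydroxy-1,4-dimethyl-2,3,3a,7,8,8a-hexahydroazulen-6(1H)-one
Conditions: [Ir(cod)(PCy3)(py)]PF6 (5 mol %), H2 (1–10 bar), CH2Cl2, rt, stopped after 1 equiv H2
Reagents that add atoms: none
Why: Hydroxyl-directed hydrogenation, in which iridium bound to the C1–OH delivers both hydrogens to the adjacent C3a=C8a alkene from the OH face (also the face anti to the C1 methyl), giving the cis ring fusion with H3a and H8a syn to OH, while the undirected, electron-poor C4=C5 enone alkene reacts more slowly.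

Step 6
Reactants: 12 (1S,3aS,8aS)-1-hydroxy-1,4-dimethyl-2,3,3a,7,8,8a-hexahydroazulen-6(1H)-one
Product: 15 (1S,3aS,5S,8aS)-1-hydroxy-1,4,4-trimethyl-5-(prop-2-en-1-yl)octahydroazulen-6(1H)-one, via lithium enolate 13 (not isolated), via kinetic allyl ketone 14 (not isolated)
Conditions: MeLi (1 equiv), THF, −78 °C; Me2CuLi (from MeLi, CuI), Et2O/THF, −40 → 0 °C; allyl iodide, HMPA, −40 → 0 °C; then NaOMe (0.2 equiv), MeOH, rt
Reagents that add atoms: lithium dimethylcuprate, [Li+].C[Cu-]C; allyl iodide, C=CCI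
Why: Cuprate conjugate addition to the β-methyl enone makes the gem-dimethyl carbon (no stereocentre) and a regiodefined enolate that is C-allylated at C5; methoxide equilibration of this epimerisable centre then gives the isomer with the allyl group pseudo-equatorial, cis to the C3a–C3 bond, so that H5 is cis to H3a.

Step 7
Reactants: 15 (1S,3aS,5S,8aS)-1-hydroxy-1,4,4-trimethyl-5-(prop-2-en-1-yl)octahydroazulen-6(1H)-one
Product: 17 (1S,3aS,5S,8aS)-1-hydroxy-1,4,4-trimethyl-5-(prop-2-en-1-yl)-1,2,3,3a,4,5,8,8a-octahydroazulen-6-yl trifluoromethanesulfonate, via potassium enolate 16 (not isolated)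
Conditions: KN(SiMe3)2 (2.2 equiv), THF, −78 °C; then PhNTf2
Reagents that add atoms: N-phenylbis(trifluoromethanesulfonimide), FC(F)(F)S(=O)(=O)N(c1ccccc1)S(=O)(=O)C(F)(F)F
Why: Kinetic deprotonation occurs at the unhindered C7 methylene (C5–H is shielded by the adjacent quaternary carbon) and O-triflation fixes the C6=C7 enol triflate, leaving C5 untouched.

Step 8
Reactants: 17 (1S,3aS,5S,8aS)-1-hydroxy-1,4,4-trimethyl-5-(prop-2-en-1-yl)-1,2,3,3a,4,5,8,8a-octahydroazulen-6-yl trifluoromethanesulfonate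
Product: 18 (1S,3aS,5R,8aS)-1,4,4,6-tetramethyl-5-(prop-2-en-1-yl)-1,2,3,3a,4,5,8,8a-octahydroazulen-1-ol
Conditions: MeMgBr (3 equiv), Fe(acac)3 (5 mol %), THF/NMP, −30 → 0 °C
Reagents that add atoms: methylmagnesium bromide, C[Mg]Br
Why: Iron-catalysed Kumada-type cross-coupling of the alkenyl triflate installs the C6 methyl on the regiodefined C6=C7 alkene without touching any stereocentre (the C5 descriptor changes from S to R only because the CIP priority of C6 changes).

Step 9
Reactants: 19 (E)-geranylacetone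
Product: 20 4-[(2S,3S)-3-{2-[(2S)-3,3-dimethyloxiran-2-yl]ethyl}-3-methyloxiran-2-yl]butan-2-one
Conditions: ent-Shi ketone (L-fructose-derived, 30 mol % per alkene), KHSO5 (Oxone), K2CO3, Bu4NHSO4, Na2B4O7 buffer (pH 10.5), MeCN/CH2(OMe)2/H2O, 0 °C
Reagents that add atoms: potassium peroxymonosulfate, [K+].[O-]S(=O)(=O)OO
Why: Shi asymmetric epoxidation, in which the chiral dioxirane epoxidises both trisubstituted alkenes through a spiro transition state, the L-series ketone giving the (S,S) internal and (S) terminal epoxides; the internal epoxide carries all the absolute stereochemistry of the right half.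

Step 10
Reactants: 20 4-[(2S,3S)-3-{2-[(2S)-3,3-dimethyloxiran-2-yl]ethyl}-3-methyloxiran-2-yl]butan-2-one
Product: 24 5-[(2S,3S)-3-{2-[(2S)-3,3-dimethyloxiran-2-yl]ethyl}-3-methyloxiran-2-yl]pent-1-en-3-one, via lithium enolate 21 (not isolated), via Mannich base 22 (not isolated), via ammonium iodide 23 (not isolated)
Conditions: LiN(iPr)2, THF, −78 °C; CH2=NMe2+ I−, −78 °C → rt; then MeI, MeOH; then aq. NaHCO3, CH2Cl2, rt
Reagents that add atoms: N,N-dimethylmethyleneiminium iodide (Eschenmoser's salt), C=[N+](C)C.[I-]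
Why: Mannich reaction of the kinetic methyl enolate, N-methylation and E1cB elimination of trimethylamine give the vinyl ketone; the epoxides are inert to these conditions.

Step 11
Reactants: 18 (1S,3aS,5R,8aS)-1,4,4,6-tetramethyl-5-(prop-2-en-1-yl)-1,2,3,3a,4,5,8,8a-octahydroazulen-1-ol; 24 5-[(2S,3S)-3-{2-[(2S)-3,3-dimethyloxiran-2-yl]ethyl}-3-methyloxiran-2-yl]pent-1-en-3-one
Product: 25 (4E)-1-[(2S,3S)-3-{2-[(2S)-3,3-dimethyloxiran-2-yl]ethyl}-3-methyloxiran-2-yl]-6-[(1S,3aS,5R,8aS)-1-hydroxy-1,4,4,6-tetramethyl-1,2,3,3a,4,5,8,8a-octahydroazulen-5-yl]hex-4-en-3-one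
Conditions: second-generation Hoveyda–Grubbs catalyst, RuCl2(H2IMes)(=CH-C6H4-2-OiPr) (5 mol %), 24 (2 equiv), CH2Cl2, 40 °C
Reagents that add atoms: none
Why: Olefin cross-metathesis between the terminal allyl alkene and the electron-poor vinyl ketone is selective for the cross product and for the E enone; the trisubstituted ring alkene, the epoxides and the tertiary alcohol are spectators.

Step 12
Reactants: 25 (4E)-1-[(2S,3S)-3-{2-[(2S)-3,3-dimethyloxiran-2-yl]ethyl}-3-methyloxiran-2-yl]-6-[(1S,3aS,5R,8aS)-1-hydroxy-1,4,4,6-tetramethyl-1,2,3,3a,4,5,8,8a-octahydroazulen-5-yl]hex-4-en-3-one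
Product: 26 triethyl({(3Z)-1-[(2S,3S)-3-{2-[(2S)-3,3-dimethyloxiran-2-yl]ethyl}-3-methyloxiran-2-yl]-6-[(1S,3aS,5R,8aS)-1-hydroxy-1,4,4,6-tetramethyl-1,2,3,3a,4,5,8,8a-octahydroazulen-5-yl]hex-3-en-3-yl}oxy)silane
Conditions: RhCl(PPh3)3 (2 mol %), Et3SiH (1.5 equiv), toluene, 50 °C; used crude
Reagents that add atoms: triethylsilane, CC[SiH](CC)CC
Why: Rhodium-catalysed 1,4-hydrosilylation of the enone gives the (Z)-silyl enol ether with the nucleophilic carbon on the linker side, a regiochemistry that enolisation of the saturated ketone could not provide.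

Step 13
Reactants: 26 triethyl({(3Z)-1-[(2S,3S)-3-{2-[(2S)-3,3-dimethyloxiran-2-yl]ethyl}-3-methyloxiran-2-yl]-6-[(1S,3aS,5R,8aS)-1-hydroxy-1,4,4,6-tetramethyl-1,2,3,3a,4,5,8,8a-octahydroazulen-5-yl]hex-3-en-3-yl}oxy)silane
Product: 28 (3S,5aS,6S,9aS)-3-hydroxy-6-{2-[(1S,3aS,5R,8aS)-1-hydroxy-1,4,4,6-tetramethyl-1,2,3,3a,4,5,8,8a-octahydroazulen-5-yl]ethyl}-2,2,5a-trimethyloctahydro-1-benzoxepin-7(2H)-one, via bis-silyl ether 27 (not isolated)
Conditions: Me3SiOTf (2.5 equiv), 2,6-di-tert-butyl-4-methylpyridine (3 equiv), CH2Cl2, −78 °C; then K2CO3, MeOH, rt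
Reagents that add atoms: none
Why: Tandem oxa-/carbacyclisation (epoxide-opening cascade, with close precedent for the unsubstituted enol silane), in which the internal epoxide oxygen attacks the tertiary carbon of the silyl-activated terminal epoxide and the bridged oxonium is opened at its tertiary carbon with inversion by the enol ether carbon through a chair transition state; this gives the trans-fused oxepane–cyclohexanone (C5a inverted, C9a retained from the epoxide) with the C6 side chain equatorial (from the Z enol ether, and secured by carbonate equilibration), the C1 alcohol being silylated only transiently.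

Step 14
Reactants: 28 (3S,5aS,6S,9aS)-3-hydroxy-6-{2-[(1S,3aS,5R,8aS)-1-hydroxy-1,4,4,6-tetramethyl-1,2,3,3a,4,5,8,8a-octahydroazulen-5-yl]ethyl}-2,2,5a-trimethyloctahydro-1-benzoxepin-7(2H)-one
Product: 29 (3S,5aS,6S,7R,9aS)-6-{2-[(1S,3aS,5R,8aS)-1-hydroxy-1,4,4,6-tetramethyl-1,2,3,3a,4,5,8,8a-octahydroazulen-5-yl]ethyl}-2,2,5a,7-tetramethyldecahydro-1-benzoxepine-3,7-diol
Conditions: MeLi, CeCl3 (5 equiv each), THF, −78 °C
Reagents that add atoms: methyllithium, [Li]C
Why: Organocerium addition to the hindered, enolisable ketone occurs by equatorial attack, because the axial trajectory is blocked by the 1,3-diaxial C5a methyl, giving the axial C7–OH cis to that methyl and the equatorial C7 methyl (7R).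

Step 15
Reactants: 29 (3S,5aS,6S,7R,9aS)-6-{2-[(1S,3aS,5R,8aS)-1-hydroxy-1,4,4,6-tetramethyl-1,2,3,3a,4,5,8,8a-octahydroazulen-5-yl]ethyl}-2,2,5a,7-tetramethyldecahydro-1-benzoxepine-3,7-diol
Product: 30 (5aS,6S,7R,9aS)-7-hydroxy-6-{2-[(1S,3aS,5R,8aS)-1-hydroxy-1,4,4,6-tetramethyl-1,2,3,3a,4,5,8,8a-octahydroazulen-5-yl]ethyl}-2,2,5a,7-tetramethyloctahydro-1-benzoxepin-3(2H)-one
Conditions: Dess–Martin periodinane, CH2Cl2, rt
Reagents that add atoms: none
Why: Dess–Martin oxidation converts the only secondary alcohol into the C3 ketone (removing the C3 stereocentre), while the two tertiary alcohols and the trisubstituted alkene are inert.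

## Compound list

1 | 3-methylanisole | COc1cccc(C)c1 | starting material
2 | methyl vinyl ketone | CC(=O)C=C | starting material
3 | 4-(4-methoxy-2-methylphenyl)butan-2-one | CC(=O)CCc1ccc(OC)cc1C | intermediate
4 | lithium 4-(4-methoxy-2-methylphenyl)but-1-en-2-olate | [Li]OC(=C)CCc1ccc(OC)cc1C | intermediate (not isolated)
5 | 1,1,1-trifluoro-6-(4-methoxy-2-methylphenyl)hexane-2,4-dione | O=C(CC(=O)C(F)(F)F)CCc1ccc(OC)cc1C | intermediate (not isolated)
6 | 1-diazo-4-(4-methoxy-2-methylphenyl)butan-2-one | [N-]=[N+]=CC(=O)CCc1ccc(OC)cc1C | intermediate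
7 | norcaradiene valence isomer of 8, 8-methoxy-10-methyltricyclo[4.4.0.0(1,5)]deca-7,9-dien-4-one | O=C1CC[C@]23[C@H]1[C@H]2C=C(OC)C=C3C | intermediate (not isolated)
8 | (8aR)-6-methoxy-4-methyl-3,8a-dihydroazulen-1(2H)-one | COC1=CC(C)=C2CCC(=O)[C@@H]2C=C1 | intermediate
9 | (1S,8aR)-6-methoxy-1,4-dimethyl-1,2,3,8a-tetrahydroazulen-1-ol (methyl cis to H8a) | COC1=CC(C)=C2CC[C@](C)(O)[C@@H]2C=C1 | intermediate (not isolated)
10 | (1S,8aR)-1-hydroxy-1,4-dimethyl-2,3,3a,8a-tetrahydroazulen-6(1H)-one (C3a epimers) | O=C1C=C[C@@H]2C(CC[C@]2(C)O)C(C)=C1 | intermediate (not isolated)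
11 | (1S)-1-hydroxy-1,4-dimethyl-2,3,7,8-tetrahydroazulen-6(1H)-one | O=C1CCC2=C(CC[C@]2(C)O)C(C)=C1 | intermediate
12 | (1S,3aS,8aS)-1-hydroxy-1,4-dimethyl-2,3,3a,7,8,8a-hexahydroazulen-6(1H)-one (H3a, H8a and OH cis) | O=C1CC[C@H]2[C@H](CC[C@]2(C)O)C(C)=C1 | intermediate
13 | dilithium salt (C1 alkoxide, C5=C6 enolate) of (1S,3aS,8aS)-1-hydroxy-1,4,4-trimethyloctahydroazulen-6(1H)-one | [Li]OC1=CC(C)(C)[C@H]2CC[C@](C)(O[Li])[C@H]2CC1 | intermediate (not isolated)
14 | (1S,3aS,8aS)-1-hydroxy-1,4,4-trimethyl-5-(prop-2-en-1-yl)octahydroazulen-6(1H)-one (C5 epimers) | O=C1CC[C@H]2[C@H](CC[C@]2(C)O)C(C)(C)C1CC=C | intermediate (not isolated)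
15 | (1S,3aS,5S,8aS)-1-hydroxy-1,4,4-trimethyl-5-(prop-2-en-1-yl)octahydroazulen-6(1H)-one | O=C1CC[C@H]2[C@H](CC[C@]2(C)O)C(C)(C)[C@@H]1CC=C | intermediate
16 | dipotassium salt (C1 alkoxide, C6=C7 enolate) of 15 | [K]OC1=CC[C@H]2[C@H](CC[C@]2(C)O[K])C(C)(C)[C@@H]1CC=C | intermediate (not isolated)
17 | (1S,3aS,5S,8aS)-1-hydroxy-1,4,4-trimethyl-5-(prop-2-en-1-yl)-1,2,3,3a,4,5,8,8a-octahydroazulen-6-yl trifluoromethanesulfonate | O=S(=O)(OC1=CC[C@H]2[C@H](CC[C@]2(C)O)C(C)(C)[C@@H]1CC=C)C(F)(F)F | intermediate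
18 | (1S,3aS,5R,8aS)-1,4,4,6-tetramethyl-5-(prop-2-en-1-yl)-1,2,3,3a,4,5,8,8a-octahydroazulen-1-ol | CC1=CC[C@H]2[C@H](CC[C@]2(C)O)C(C)(C)[C@@H]1CC=C | intermediate
19 | (E)-geranylacetone, (5E)-6,10-dimethylundeca-5,9-dien-2-one | CC(=O)CC/C=C(\C)CCC=C(C)C | starting material
20 | 4-[(2S,3S)-3-{2-[(2S)-3,3-dimethyloxiran-2-yl]ethyl}-3-methyloxiran-2-yl]butan-2-one | CC(=O)CC[C@@H]1O[C@@]1(C)CC[C@@H]1OC1(C)C | intermediate
21 | lithium enolate (methyl side) of 20 | [Li]OC(=C)CC[C@@H]1O[C@@]1(C)CC[C@@H]1OC1(C)C | intermediate (not isolated)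
22 | 1-(dimethylamino)-5-[(2S,3S)-3-{2-[(2S)-3,3-dimethyloxiran-2-yl]ethyl}-3-methyloxiran-2-yl]pentan-3-one | CN(C)CCC(=O)CC[C@@H]1O[C@@]1(C)CC[C@@H]1OC1(C)C | intermediate (not isolated)
23 | N,N,N-trimethylammonium iodide of 22 | C[N+](C)(C)CCC(=O)CC[C@@H]1O[C@@]1(C)CC[C@@H]1OC1(C)C.[I-] | intermediate (not isolated)
24 | 5-[(2S,3S)-3-{2-[(2S)-3,3-dimethyloxiran-2-yl]ethyl}-3-methyloxiran-2-yl]pent-1-en-3-one | C=CC(=O)CC[C@@H]1O[C@@]1(C)CC[C@@H]1OC1(C)C | intermediate
25 | (4E)-enone from 18 and 24 (name as in step 11) | CC1=CC[C@H]2[C@H](CC[C@]2(C)O)C(C)(C)[C@@H]1C/C=C/C(=O)CC[C@@H]1O[C@@]1(C)CC[C@@H]1OC1(C)C | intermediate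
26 | (3Z)-triethylsilyl enol ether of the saturated ketone (name as in step 12) | CC1=CC[C@H]2[C@H](CC[C@]2(C)O)C(C)(C)[C@@H]1CC/C=C(\O[Si](CC)(CC)CC)CC[C@@H]1O[C@@]1(C)CC[C@@H]1OC1(C)C | intermediate
27 | bis(trimethylsilyl) ether (azulene C1–O and benzoxepine C3–O) of 28 | CC1=CC[C@H]2[C@H](CC[C@]2(C)O[Si](C)(C)C)C(C)(C)[C@@H]1CC[C@H]1[C@]2(C)CC[C@H](O[Si](C)(C)C)C(C)(C)O[C@H]2CCC1=O | intermediate (not isolated)
28 | (3S,5aS,6S,9aS)-3-hydroxy-6-{2-[(1S,3aS,5R,8aS)-1-hydroxy-1,4,4,6-tetramethyl-1,2,3,3a,4,5,8,8a-octahydroazulen-5-yl]ethyl}-2,2,5a-trimethyloctahydro-1-benzoxepin-7(2H)-one | CC1=CC[C@H]2[C@H](CC[C@]2(C)O)C(C)(C)[C@@H]1CC[C@H]1[C@]2(C)CC[C@H](O)C(C)(C)O[C@H]2CCC1=O | intermediate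
29 | (3S,5aS,6S,7R,9aS)-6-{2-[(1S,3aS,5R,8aS)-1-hydroxy-1,4,4,6-tetramethyl-1,2,3,3a,4,5,8,8a-octahydroazulen-5-yl]ethyl}-2,2,5a,7-tetramethyldecahydro-1-benzoxepine-3,7-diol | CC1=CC[C@H]2[C@H](CC[C@]2(C)O)C(C)(C)[C@@H]1CC[C@H]1[C@]2(C)CC[C@H](O)C(C)(C)O[C@H]2CC[C@@]1(C)O | intermediate
30 | (5aS,6S,7R,9aS)-7-hydroxy-6-{2-[(1S,3aS,5R,8aS)-1-hydroxy-1,4,4,6-tetramethyl-1,2,3,3a,4,5,8,8a-octahydroazulen-5-yl]ethyl}-2,2,5a,7-tetramethyloctahydro-1-benzoxepin-3(2H)-one | CC1=CC[C@H]2[C@H](CC[C@]2(C)O)C(C)(C)[C@@H]1CC[C@H]1[C@]2(C)CCC(=O)C(C)(C)O[C@H]2CC[C@@]1(C)O | target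

## Step count and risks

Total: 15 steps. Longest linear sequence: 13 steps (steps 1–8, then 11–15); the geranylacetone branch (steps 9–10) joins at step 11.

Three steps most likely to fail:

**Step 3 (together with the chirality relay into step 4).** The level and sense of induction for this substrate are unproven, C8a–H of 8 is labile, and the diastereoselectivity of the organocerium addition translates directly into the ee of 11. Fallback, setting out from 6 and coming back at 11: 6 is cyclised with achiral Rh2(OAc)4 to the racemic azulenone F1, which Et3N isomerises to the conjugated trienone 6-methoxy-4-methyl-3,4-dihydroazulen-1(2H)-one F2, in which C8a is sp2 and the labile centre is gone. The absolute configuration is then set by reagent control instead of by the carbene step: catalytic enantioselective 1,2-methylation of the α-substituted cyclopentenone carbonyl (Me2Zn, Ti(OiPr)4, chiral trans-cyclohexane-1,2-bis(sulfonamide) diol ligand) gives the (1S) tertiary allylic alcohol F3. Buffered hydrolysis of the enol ether (oxalic acid on wet SiO2) and DBU equilibration converge on 11, because the C4 centre of F2 and F3 becomes sp2.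

**Step 5.** The alkene is tetrasubstituted and part of an electron-poor dienone, and the C4=C5 bond may be over-reduced.

**Step 6.** SN2 allylation of a hindered cuprate-derived enolate next to a quaternary carbon can be sluggish, and the C5 ratio rests on equilibration. Fallback, setting out from 12 and coming back at 15: the cuprate addition is run with Me3SiCl so that the enolate and the C1 alkoxide are captured as the bis(trimethylsilyl) compound F4. The silyl enol ether is then allylated regiospecifically through a π-allylpalladium electrophile (allyl methyl carbonate, Pd2(dba)3, dppe, THF) instead of by SN2 alkylation, and K2CO3/MeOH removes the remaining silyl group and equilibrates C5 to give 15.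

## Further compounds

F1 | step 3 | racemic 6-methoxy-4-methyl-3,8a-dihydroazulen-1(2H)-one | COC1=CC(C)=C2CCC(=O)C2C=C1
F2 | step 3 | 6-methoxy-4-methyl-3,4-dihydroazulen-1(2H)-one (racemic at C4) | COC1=CC(C)C2=C(C=C1)C(=O)CC2
F3 | step 3 | (1S)-6-methoxy-1,4-dimethyl-1,2,3,4-tetrahydroazulen-1-ol (C4 epimers) | COC1=CC(C)C2=C(C=C1)[C@@](C)(O)CC2
F4 | step 6 | trimethyl{[(1S,3aS,8aS)-1,4,4-trimethyl-6-(trimethylsilyloxy)-1,2,3,3a,4,7,8,8a-octahydroazulen-1-yl]oxy}silane | C[Si](C)(C)OC1=CC(C)(C)[C@H]2CC[C@](C)(O[Si](C)(C)C)[C@H]2CC1
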